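**Retrosynthetic overview**

- The strategy rests on butenolide C5 (ring O1–C2(=O)–C3(OH)=C4(Ph)–C5). It carries O1, the methyl ester carbon and the C6 methylene of the chroman arm, so it is the α-carbon of an α-hydroxy acid, and (S)-3-(4-hydroxyphenyl)lactic acid supplies O1, C5, the ester carbon, C6 and the aryl ring.
- The butenolide is closed last: O1–C2 by esterification with a benzyloxy(phosphono)acetic acid, then C3=C4 by intramolecular Horner–Wadsworth–Emmons reaction. The C3 oxygen travels as a benzyl ether and is freed by the final hydrogenolysis.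
- C4–C5 is made by C-benzoylation of the lithium enolate of a cis 2-tert-butyl-1,3-dioxolan-4-one with benzoyl chloride (C5 as nucleophile, C4 as electrophile). The pivalaldehyde acetal is a temporary ring that holds the configuration while C5 is planar; methanolysis then opens it and turns its carbonyl into the methyl ester.
- Ring order: chroman first (acid-mediated annulation of the phenol with 2-methylbut-3-en-2-ol), then the temporary dioxolanone, then the butenolide.

Key step: step 5

Assumption: triethyl phosphonoacetate, benzyl alcohol and 4-acetamidobenzenesulfonyl azide are taken as commercial, and the phosphonate-bearing carbon of 16, 17 and 18 is racemic or epimeric without consequence because it becomes the sp2 carbon C3.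

**Route**

Step 1
Reactants: 1 (S)-3-(4-hydroxyphenyl)lactic acid
Product: 2 methyl (S)-2-hydroxy-3-(4-hydroxyphenyl)propanoate
Conditions: MeOH, H2SO4 (cat.), reflux
Reagents that add atoms: methanol, CO
Why: Fischer esterification of the carboxylic acid in excess methanol; the phenol and the secondary alcohol do not react and the α-carbon is not enolised under acid, so the (S) configuration is kept.

Step 2
Reactants: 2 methyl (S)-2-hydroxy-3-(4-hydroxyphenyl)propanoate; 3 2-methylbut-3-en-2-ol
Product: 5 methyl (S)-3-(2,2-dimethylchroman-6-yl)-2-hydroxypropanoate, via ortho-prenylphenol 4 (not isolated)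
Conditions: 3 (1.3 equiv, slow addition), Amberlyst 15, ClCH2CH2Cl, 70 °C
Reagents that add atoms: none
Why: Friedel–Crafts ortho-prenylation of the para-blocked phenol by the dimethylallyl cation from 3 gives 4, whose phenol OH adds to the trisubstituted alkene in the Markovnikov sense (acid-catalysed hydroalkoxylation) to close the chroman ring; the two ortho positions are equivalent and the α-hydroxy ester centre is untouched.

Step 3
Reactants: 5 methyl (S)-3-(2,2-dimethylchroman-6-yl)-2-hydroxypropanoate
Product: 6 (S)-3-(2,2-dimethylchroman-6-yl)-2-hydroxypropanoic acid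
Conditions: LiOH·H2O (1.5 equiv), THF–H2O, 0 °C to rt; then HCl (pH 2–3)
Reagents that add atoms: lithium hydroxide, [Li+].[OH-]
Why: Saponification of the methyl ester at low temperature is much faster than α-deprotonation of an α-hydroxy ester, so the stereocentre should not racemise; the chroman ether is inert to base and to the brief acidification.

Step 4
Reactants: 6 (S)-3-(2,2-dimethylchroman-6-yl)-2-hydroxypropanoic acid; 7 pivalaldehyde
Product: 8 (2S,5S)-2-tert-butyl-5-[(2,2-dimethylchroman-6-yl)methyl]-1,3-dioxolan-4-one (cis)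
Conditions: 7 (2 equiv), p-TsOH·H2O (cat.), H2SO4 (cat.), pentane, reflux, Dean–Stark; crystallisation or chromatography
Reagents that add atoms: none
Why: Acid-catalysed acetalisation of the α-hydroxy acid with water removal sets the acetal centre C2 under thermodynamic control from the existing C5 centre (tert-butyl and arylmethyl cis); the minor trans isomer must be removed because it would lead into the enantiomeric series.

Step 5
Reactants: 8 (2S,5S)-2-tert-butyl-5-[(2,2-dimethylchroman-6-yl)methyl]-1,3-dioxolan-4-one; 9 benzoyl chloride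
Product: 11 (2S,5R)-5-benzoyl-2-tert-butyl-5-[(2,2-dimethylchroman-6-yl)methyl]-1,3-dioxolan-4-one, via lithium enolate 10 (not isolated)
Conditions: LDA (LiN(iPr)2, 1.1 equiv), THF, −78 °C; enolate cannulated into 9 (1.5 equiv), THF, −78 to −40 °C; aq NH4Cl
Reagents that add atoms: none
Why: LDA removes H-5 to give the planar lithium enolate 10, in which the original stereocentre is erased while its information is kept at the acetal carbon C2. The enolate carbon attacks benzoyl chloride by addition–elimination, a Claisen-type C-acylation of a lithium ester enolate; the closest known reactions are the alkylations, aldol additions and acylations of 2-tert-butyl-1,3-dioxolan-4-one enolates with self-regeneration of the stereocentre. One C–C bond (butenolide C4–C5) is formed and no ring is closed. The new quaternary centre is controlled by the tert-butyl group, which shields its own face of the nearly flat ring, so benzoyl enters trans to it and takes the place of the former hydrogen, giving overall retention and the (2S,5R) product. The step needs this facial selectivity and C- over O-acylation; the latter is secured by the tightly O-bound lithium counter-ion in THF without polar additives, by the acid chloride as acyl donor, and by inverse addition at −78 °C, which also keeps the thermally labile enolate from condensing with itself or with the product. The product has no α-hydrogen, so proton transfer to unreacted enolate and double acylation cannot occur.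

Step 6
Reactants: 11 (2S,5R)-5-benzoyl-2-tert-butyl-5-[(2,2-dimethylchroman-6-yl)methyl]-1,3-dioxolan-4-one
Product: 12 methyl (R)-2-[(2,2-dimethylchroman-6-yl)methyl]-2-hydroxy-3-oxo-3-phenylpropanoate
Conditions: NaOMe (0.2 equiv), MeOH–THF, −20 to 0 °C; AcOH quench
Reagents that add atoms: methanol, CO
Why: Methoxide adds to the acylal-type lactone carbonyl (transesterification) and the hemiacetal alkoxide released loses pivalaldehyde, giving the methyl ester and the free tertiary alcohol without touching the quaternary centre; catalytic base, low temperature and an acidic quench are chosen to hold back retro-Claisen attack on the benzoyl ketone and C-to-O benzoyl shift in the product alkoxide.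

Step 7
Reactants: 13 triethyl phosphonoacetate
Product: 14 ethyl 2-diazo-2-(diethoxyphosphoryl)acetate
Conditions: p-ABSA (1.1 equiv), DBU (1.2 equiv), MeCN, 0 °C to rt
Reagents that add atoms: 4-acetamidobenzenesulfonyl azide (p-ABSA), CC(=O)Nc1ccc(cc1)S(=O)(=O)N=[N+]=[N-]
Why: Regitz diazo transfer from the sulfonyl azide to the DBU-generated anion of the doubly activated methylene group.

Step 8
Reactants: 14 ethyl 2-diazo-2-(diethoxyphosphoryl)acetate; 15 benzyl alcohol
Product: 16 ethyl 2-(benzyloxy)-2-(diethoxyphosphoryl)acetate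
Conditions: 15 (1.5 equiv), Rh2(OAc)4 (1 mol %), toluene, 80 °C
Reagents that add atoms: none
Why: Rh2(OAc)4-catalysed loss of nitrogen gives a rhodium carbenoid that inserts into the O–H bond of benzyl alcohol (carbenoid O–H insertion), placing the benzyloxy group on the phosphonate carbon.

Step 9
Reactants: 16 ethyl 2-(benzyloxy)-2-(diethoxyphosphoryl)acetate
Product: 17 2-(benzyloxy)-2-(diethoxyphosphoryl)acetic acid
Conditions: NaOH (1.0 equiv), EtOH–H2O, 0 °C to rt; then HCl (pH 2)
Reagents that add atoms: sodium hydroxide, [Na+].[OH-]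
Why: Selective saponification of the carboxylic ethyl ester with one equivalent of hydroxide, since phosphonate diethyl esters hydrolyse far more slowly under these conditions.

Step 10
Reactants: 12 methyl (R)-2-[(2,2-dimethylchroman-6-yl)methyl]-2-hydroxy-3-oxo-3-phenylpropanoate; 17 2-(benzyloxy)-2-(diethoxyphosphoryl)acetic acid
Product: 18 methyl (R)-2-{[2-(benzyloxy)-2-(diethoxyphosphoryl)acetyl]oxy}-2-[(2,2-dimethylchroman-6-yl)methyl]-3-oxo-3-phenylpropanoate (epimers at the phosphonate carbon)
Conditions: 17 (1.5 equiv), DCC (1.6 equiv), DMAP (0.1 equiv), CH2Cl2, 0 °C to rt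
Reagents that add atoms: none
Why: Steglich carbodiimide esterification of the tertiary alcohol (forming O1–C2), helped by the ability of α-phosphono acids to acylate hindered alcohols through the derived ketene; the quaternary centre is not involved.

Step 11
Reactants: 18 methyl (R)-2-{[2-(benzyloxy)-2-(diethoxyphosphoryl)acetyl]oxy}-2-[(2,2-dimethylchroman-6-yl)methyl]-3-oxo-3-phenylpropanoate
Product: 19 methyl (R)-4-(benzyloxy)-2-[(2,2-dimethylchroman-6-yl)methyl]-5-oxo-3-phenyl-2,5-dihydrofuran-2-carboxylate
Conditions: NaH (1.1 equiv), THF, 0 °C to rt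
Reagents that add atoms: none
Why: Intramolecular Horner–Wadsworth–Emmons reaction: the phosphonate carbanion adds to the neighbouring phenyl ketone in a five-membered ring closure and the oxaphosphetane collapses with loss of diethyl phosphate to give the C3=C4 bond; attack on the methyl ester instead (Dieckmann mode) gives an adduct that cannot be deprotonated and so reverts.

Step 12
Reactants: 19 methyl (R)-4-(benzyloxy)-2-[(2,2-dimethylchroman-6-yl)methyl]-5-oxo-3-phenyl-2,5-dihydrofuran-2-carboxylate
Product: 20 4'-dehydroxy aspernolide A, methyl (R)-2-[(2,2-dimethylchroman-6-yl)methyl]-4-hydroxy-5-oxo-3-phenyl-2,5-dihydrofuran-2-carboxylate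
Conditions: H2 (1 atm), 10% Pd/C, EtOAc, rt
Reagents that add atoms: none
Why: Hydrogenolysis of the benzylic C–O bond of the benzyl enol ether frees the C3 enol, while the tetrasubstituted conjugated C3=C4 bond, the aryl rings and the quaternary centre should not be reduced under one atmosphere of hydrogen at room temperature.

**Compound list**

1 | (S)-3-(4-hydroxyphenyl)lactic acid | O=C(O)[C@@H](O)Cc1ccc(O)cc1 | starting material
2 | methyl (S)-2-hydroxy-3-(4-hydroxyphenyl)propanoate | COC(=O)[C@@H](O)Cc1ccc(O)cc1 | intermediate
3 | 2-methylbut-3-en-2-ol | CC(C)(O)C=C | starting material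
4 | methyl (S)-2-hydroxy-3-[4-hydroxy-3-(3-methylbut-2-en-1-yl)phenyl]propanoate | COC(=O)[C@@H](O)Cc1ccc(O)c(CC=C(C)C)c1 | intermediate
5 | methyl (S)-3-(2,2-dimethylchroman-6-yl)-2-hydroxypropanoate | COC(=O)[C@@H](O)Cc1ccc2c(c1)CCC(C)(C)O2 | intermediate
6 | (S)-3-(2,2-dimethylchroman-6-yl)-2-hydroxypropanoic acid | O=C(O)[C@@H](O)Cc1ccc2c(c1)CCC(C)(C)O2 | intermediate
7 | pivalaldehyde | CC(C)(C)C=O | starting material
8 | (2S,5S)-2-tert-butyl-5-[(2,2-dimethylchroman-6-yl)methyl]-1,3-dioxolan-4-one | CC(C)(C)[C@@H]1OC(=O)[C@H](Cc2ccc3c(c2)CCC(C)(C)O3)O1 | intermediate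
9 | benzoyl chloride | O=C(Cl)c1ccccc1 | starting material
10 | lithium enolate of 8 | CC(C)(C)[C@@H]1OC(O[Li])=C(Cc2ccc3c(c2)CCC(C)(C)O3)O1 | intermediate
11 | (2S,5R)-5-benzoyl-2-tert-butyl-5-[(2,2-dimethylchroman-6-yl)methyl]-1,3-dioxolan-4-one | CC(C)(C)[C@@H]1OC(=O)[C@@](Cc2ccc3c(c2)CCC(C)(C)O3)(C(=O)c2ccccc2)O1 | intermediate
12 | methyl (R)-2-[(2,2-dimethylchroman-6-yl)methyl]-2-hydroxy-3-oxo-3-phenylpropanoate | COC(=O)[C@@](O)(Cc1ccc2c(c1)CCC(C)(C)O2)C(=O)c1ccccc1 | intermediate
13 | triethyl phosphonoacetate | CCOC(=O)CP(=O)(OCC)OCC | starting material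
14 | ethyl 2-diazo-2-(diethoxyphosphoryl)acetate | CCOC(=O)C(=[N+]=[N-])P(=O)(OCC)OCC | intermediate
15 | benzyl alcohol | OCc1ccccc1 | starting material
16 | ethyl 2-(benzyloxy)-2-(diethoxyphosphoryl)acetate | CCOC(=O)C(OCc1ccccc1)P(=O)(OCC)OCC | intermediate
17 | 2-(benzyloxy)-2-(diethoxyphosphoryl)acetic acid | OC(=O)C(OCc1ccccc1)P(=O)(OCC)OCC | intermediate
18 | methyl (R)-2-{[2-(benzyloxy)-2-(diethoxyphosphoryl)acetyl]oxy}-2-[(2,2-dimethylchroman-6-yl)methyl]-3-oxo-3-phenylpropanoate | COC(=O)[C@@](OC(=O)C(OCc1ccccc1)P(=O)(OCC)OCC)(Cc1ccc2c(c1)CCC(C)(C)O2)C(=O)c1ccccc1 | intermediate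
19 | methyl (R)-4-(benzyloxy)-2-[(2,2-dimethylchroman-6-yl)methyl]-5-oxo-3-phenyl-2,5-dihydrofuran-2-carboxylate | COC(=O)[C@]1(Cc2ccc3c(c2)CCC(C)(C)O3)OC(=O)C(OCc2ccccc2)=C1c1ccccc1 | intermediate
20 | 4'-dehydroxy aspernolide A, methyl (R)-2-[(2,2-dimethylchroman-6-yl)methyl]-4-hydroxy-5-oxo-3-phenyl-2,5-dihydrofuran-2-carboxylate | COC(=O)[C@]1(Cc2ccc3c(c2)CCC(C)(C)O3)OC(=O)C(O)=C1c1ccccc1 | target

**Step count**

Total steps: 12. Longest linear sequence: 9 (steps 1–6 and 10–12); steps 7–9 prepare the phosphonate acid 17.

**Steps most likely to fail**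

Step 5. The enolate may be acylated on oxygen, or may condense with itself before it is trapped. The fallback sets out from 8. Enolate 10, generated as before, is quenched with benzaldehyde (THF, −78 °C) in an aldol addition, again anti to tert-butyl. This should give (2S,5R)-2-tert-butyl-5-[(2,2-dimethylchroman-6-yl)methyl]-5-[hydroxy(phenyl)methyl]-1,3-dioxolan-4-one F1 as a mixture of carbinol epimers. Oxidation with Dess–Martin periodinane (CH2Cl2, NaHCO3) removes that mixture and returns to the route at 11.

Step 6. Methoxide may attack the benzoyl carbonyl (retro-Claisen debenzoylation), or the liberated tertiary alkoxide may shift the benzoyl group from carbon to oxygen; either destroys the quaternary centre. The fallback sets out from 11 and carries C4 through the ring opening at the alcohol oxidation level. NaBH4 (THF–MeOH, −40 °C) reduces the ketone to (2S,5R)-2-tert-butyl-5-[(2,2-dimethylchroman-6-yl)methyl]-5-[hydroxy(phenyl)methyl]-1,3-dioxolan-4-one F2, which has the same constitution as F1. NaOMe in MeOH then opens the acetal to methyl (2R)-2-[(2,2-dimethylchroman-6-yl)methyl]-2,3-dihydroxy-3-phenylpropanoate F3. IBX (EtOAc, 70 °C) oxidises only the secondary benzylic alcohol and returns to the route at 12.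

Step 10. Acylation of the hindered, electron-poor tertiary alcohol by the bulky phosphono acid may stall, or be outrun by base-induced benzoyl migration. The fallback sets out from 12 and closes the ring by aldol condensation instead of olefination. The small and more reactive benzyloxyacetyl chloride (pyridine, DMAP, CH2Cl2, 0 °C) should give methyl (R)-2-{[(benzyloxy)acetyl]oxy}-2-[(2,2-dimethylchroman-6-yl)methyl]-3-oxo-3-phenylpropanoate F4. LiHMDS (LiN(SiMe3)2, THF, −78 °C, cold quench to stay under kinetic control) adds the ester enolate to the ketone, giving methyl (2R)-4-(benzyloxy)-2-[(2,2-dimethylchroman-6-yl)methyl]-3-hydroxy-5-oxo-3-phenyltetrahydrofuran-2-carboxylate F5. Acid-catalysed dehydration (p-TsOH, toluene, 80 °C) returns to the route at 19, and steps 7–9 and 11 are then not needed.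

**Further compounds**

F1 | step 5 | (2S,5R)-2-tert-butyl-5-[(2,2-dimethylchroman-6-yl)methyl]-5-[hydroxy(phenyl)methyl]-1,3-dioxolan-4-one | CC(C)(C)[C@@H]1OC(=O)[C@@](Cc2ccc3c(c2)CCC(C)(C)O3)(C(O)c2ccccc2)O1
F2 | step 6 | (2S,5R)-2-tert-butyl-5-[(2,2-dimethylchroman-6-yl)methyl]-5-[hydroxy(phenyl)methyl]-1,3-dioxolan-4-one | CC(C)(C)[C@@H]1OC(=O)[C@@](Cc2ccc3c(c2)CCC(C)(C)O3)(C(O)c2ccccc2)O1
F3 | step 6 | methyl (2R)-2-[(2,2-dimethylchroman-6-yl)methyl]-2,3-dihydroxy-3-phenylpropanoate | COC(=O)[C@@](O)(Cc1ccc2c(c1)CCC(C)(C)O2)C(O)c1ccccc1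
F4 | step 10 | methyl (R)-2-{[(benzyloxy)acetyl]oxy}-2-[(2,2-dimethylchroman-6-yl)methyl]-3-oxo-3-phenylpropanoate | COC(=O)[C@@](OC(=O)COCc1ccccc1)(Cc1ccc2c(c1)CCC(C)(C)O2)C(=O)c1ccccc1
F5 | step 10 | methyl (2R)-4-(benzyloxy)-2-[(2,2-dimethylchroman-6-yl)methyl]-3-hydroxy-5-oxo-3-phenyltetrahydrofuran-2-carboxylate | COC(=O)[C@]1(Cc2ccc3c(c2)CCC(C)(C)O3)OC(=O)C(OCc2ccccc2)C1(O)c1ccccc1
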